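(The data stem from a simulated flask for substances that don't exist; the scatter is artificial.)

**The constants.** The rate constants are hidden, but one combination of them can be read from the fractions left.

all flasks: left-handed substrate 0.051 M; right-handed substrate 0.051 M; reagent 0.153 M
- alder: free catalyst 51 µM; racemization catalyst 0.35 mM; run made earlier
- maple: free catalyst 51 µM; racemization catalyst 0.53 mM; run made earlier
- cedar: free catalyst 76 µM; racemization catalyst 0.71 mM; run made earlier
- flask: free catalyst 51 µM; racemization catalyst 0.71 mM; time 5.0 min
- alder (time / min: left-handed product / %, right-handed product / %, left-handed substrate / %): 0.500: 6, 3, 40; 1.50: 14, 10, 34; 3.00: 27, 16, 22; 4.00: 31, 22, 21; 6.00: 45, 26, 16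
- maple (time / min: left-handed product / %, right-handed product / %, left-handed substrate / %): 0.500: 6, 2, 41; 0.833: 13, 9, 39; 1.50: 16, 12, 35; 3.00: 28, 18, 22; 6.00: 41, 29, 17
- cedar (time / min: left-handed product / %, right-handed product / %, left-handed substrate / %): 1.33: 21, 13, 30; 2.50: 33, 21, 23; 4.00: 35, 23, 19; 5.00: 44, 31, 15; 6.00: 44, 28, 11

(readings scatter by 2 percentage points)
- free catalyst is single-handed; left-handed substrate and right-handed substrate are mirror images of each other, charged as a racemate, each of them at the stated concentration
- the numbers in the tables scatter with a standard deviation of 2 percentage points
- on the list of suspects stand: reagent -> decomposition product; reagent + free catalyst + left-handed substrate -> free catalyst + left-handed product; 2 free catalyst <-> resting dimer; reagent + free catalyst + right-handed substrate -> free catalyst + right-handed product; left-handed substrate + racemization catalyst <-> right-handed substrate + racemization catalyst; left-handed product <-> right-handed product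
- an excess is the difference of the two amounts in percent of their sum
- an excess is below zero if the other one leads
- left-handed product and right-handed product together, in percent of the left-handed substrate and right-handed substrate charged together, at 5.0 min
- excess of left-handed product over right-handed product in the product at 5.0 min
- whether the exchange between left-handed substrate and right-handed substrate keeps pace with the reaction: how far the product's excess at 5.0 min gets from its value without exchange to its value with instant exchange (above 80% keeps pace, below 20% hardly takes part, else lags behind)

**Gap rate.** Lump both substrates and suppose each round runs as reagent times substrate times free catalyst, with the free catalyst returned. Then the logarithm of (fraction of reagent left ÷ fraction of substrate left) climbs in a straight line from zero. The substrates together are the limiting reagent, 66.7% of the reagent charge, so the fraction of reagent left is one minus that share times the fraction reacted.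

Alder and maple have the flask's charges except for racemization catalyst, so you pool them. At 3.00 min the slope reads 0.0790 min⁻¹, and at 6.00 min it reads 0.0977 min⁻¹. Their mean, 0.0883 min⁻¹, is the gap rate, the slope of that logarithm.

**The curve.** For the flask, the fraction of substrate left starts down at 0.265 min⁻¹. It reaches 0.5, where product crosses substrate, at 3.26 min. At 5.0 min your reckoning gives 62.5% product. After that substrate runs towards zero and reagent towards 33.3% of its charge.

**The forecast.** By another road, “Total product follows roughly first-order decay”, the forecast says 63% (59% to 67%), an excess of 19.5% (16.5% to 23%), and that the exchange lags behind.

**The result.** The flask gives 60.7% product and an excess of 20.3%, and the exchange lags behind, getting 59% of the way.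

    reagent → decomposition product (k = 8.20 × 10⁻⁶ s⁻¹)
    reagent + free catalyst + left-handed substrate → free catalyst + left-handed product (k = 980 L² mol⁻² s⁻¹)
    2 free catalyst ⇌ resting dimer, settled at all times (K = 5000 L mol⁻¹)
    reagent + free catalyst + right-handed substrate → free catalyst + right-handed product (k = 510 L² mol⁻² s⁻¹)
    left-handed substrate + racemization catalyst ⇌ right-handed substrate + racemization catalyst, rate k5*[racemization catalyst]*[left-handed substrate] forward; the back reaction follows from the equilibrium constant (k = 8.60 L mol⁻¹ s⁻¹)
    left-handed product ⇌ right-handed product (k = 7.10 × 10⁻⁴ s⁻¹)

Its fractions left at 5.0 min, 59% of reagent against 39.3% of substrate, give a gap rate of 0.0823 min⁻¹. The neighbour charged with 1.3 × 10⁻⁴ M of free catalyst keeps 57.3% of it free against 72.9% in the flask, the rest sitting outside the working round as resting dimer, so scaling by free catalyst makes its gap rate 0.165 min⁻¹, faster and about twice the flask's. That predicts 79.4% product, and the neighbour stands at 79.2%.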